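**Retrosynthetic overview**
1. Target ⇒ bis-TBS ether; the ten-membered carbocycle is opened at C1=C10 (ring-closing metathesis, which in a ten-membered ring should give the required Z trisubstituted alkene).
2. C8–O acyl bond ⇒ (S)-Roche acid; C11=C13 ⇒ Mannich methylenation of the saturated γ-lactone.
3. Key disconnection C7–C8: a ketyl radical from a C5 β,γ-unsaturated aldehyde adds to C7 of a γ-alkenyl butenolide, anti to the C6 substituent; C7 and C8 are both set here.
4. Butenolide ⇒ (Z)-enal + propiolate (catalytic asymmetric alkynylation sets C6, then semi-hydrogenation and lactonisation); (Z)-enal ⇒ propargyl alcohol + butenyl Grignard reagent (anti-carbomagnesiation sets the C4=C5 geometry).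
5. Ring order: five-membered lactone first (step 5), ten-membered carbocycle second (step 12).

Assumption: positions are quoted in germacrane numbering (C6 lactone carbinol carbon, C7 ring-fusion carbon, C8 acyloxy carbon, C11/C12/C13 lactone α-carbon, carbonyl and exocyclic CH2, C14 methyl on C10, C15 CH2OH on C4); TBS = tert-butyldimethylsilyl; Grignard solution 2 is bought.

**Step 1**
Reactants: 1 prop-2-yn-1-ol; 2 but-3-en-1-ylmagnesium bromide
Product: 4 (2Z)-2-(but-3-en-1-yl)-3-iodoprop-2-en-1-ol, via magnesium chelate 3 (not isolated)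
Conditions: 2 (2.6 equiv), CuI (10 mol %), Et2O–THF, 0 °C to reflux, 12 h; then I2 (1.3 equiv), −40 to 0 °C
Reagents that add atoms: iodine, II
Why: Copper-catalysed anti-carbomagnesiation of the propargylic alkoxide (Duboudin–Jousseaume reaction) puts the butenyl group on C4 and magnesium on C5 cis to the CH2O arm in chelate 3, so iodinolysis with retention fixes the C4=C5 geometry of the target.

**Step 2**
Reactants: 4 (2Z)-2-(but-3-en-1-yl)-3-iodoprop-2-en-1-ol
Product: 5 tert-butyl{[(2Z)-2-(but-3-en-1-yl)-3-iodoprop-2-en-1-yl]oxy}dimethylsilane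
Conditions: TBSCl, imidazole, CH2Cl2, 0 °C to rt
Reagents that add atoms: tert-butyldimethylsilyl chloride (TBSCl), CC(C)(C)[Si](C)(C)Cl
Why: Standard silylation of the primary allylic alcohol (C15–OH), which must be masked before the lithiation and all later steps.

**Step 3**
Reactants: 5 tert-butyl{[(2Z)-2-(but-3-en-1-yl)-3-iodoprop-2-en-1-yl]oxy}dimethylsilane
Product: 7 (2Z)-3-[(TBSO)methyl]hepta-2,6-dienal, via vinyllithium 6 (not isolated)
Conditions: t-BuLi (2.1 equiv), Et2O, −78 °C, 15 min; DMF (3 equiv), −78 to 0 °C; H2O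
Reagents that add atoms: N,N-dimethylformamide (DMF), CN(C)C=O
Why: Iodine–lithium exchange proceeds with retention of alkene geometry and formylation with DMF gives the (Z)-enal (C6), the reaction being kept at −78 °C in ether so that 1,4-silyl migration to carbon stays slow.

**Step 4**
Reactants: 7 (2Z)-3-[(TBSO)methyl]hepta-2,6-dienal; 8 methyl prop-2-ynoate
Product: 10 methyl (4R,5Z)-6-[(TBSO)methyl]-4-hydroxydeca-5,9-dien-2-ynoate, via alkynylzinc 9 (not isolated)
Conditions: 8 (2.8 equiv), Me2Zn (2.9 equiv), (S,S)-ProPhenol (20 mol %), Ph3P=O (40 mol %), toluene, 4 °C, 48 h; H2O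
Reagents that add atoms: none
Why: Dinuclear zinc–ProPhenol asymmetric alkynylation (Trost alkynylation) adds alkynylzinc 9 to the Si face of the enal carbonyl and so sets C6 as the 4R alcohol; the ligand antipode is the one matched to that face, and the sense is checked by Mosher analysis of 10.

**Step 5**
Reactants: 10 methyl (4R,5Z)-6-[(TBSO)methyl]-4-hydroxydeca-5,9-dien-2-ynoate
Product: 12 (5S)-5-{(1Z)-2-[(TBSO)methyl]hexa-1,5-dien-1-yl}furan-2(5H)-one, via hydroxy enoate 11 (not isolated)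
Conditions: H2 (1 atm), Pd/CaCO3 poisoned with Pb(OAc)2 (Lindlar catalyst), quinoline, EtOAc, rt, stopped after 1 equiv H2; then PPTS (10 mol %), CH2Cl2, rt
Reagents that add atoms: none
Why: Lindlar semi-hydrogenation gives the (Z)-γ-hydroxy enoate 11, which lactonises to the butenolide without touching C6 (the descriptor changes from R to S only through CIP priorities).

**Step 6**
Reactants: 13 3-methylbut-3-en-1-ol
Product: 14 3-methylbut-3-enal
Conditions: Dess–Martin periodinane, NaHCO3, CH2Cl2, 0 °C; short silica plug, kept cold, used at once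
Reagents that add atoms: none
Why: Buffered Dess–Martin oxidation gives the β,γ-unsaturated aldehyde without isomerisation to the conjugated enal.

**Step 7 (key step)**
Reactants: 12 (5S)-5-{(1Z)-2-[(TBSO)methyl]hexa-1,5-dien-1-yl}furan-2(5H)-one; 14 3-methylbut-3-enal
Product: 15 (4R,5R)-4-[(1S)-1-hydroxy-3-methylbut-3-en-1-yl]-5-{(1Z)-2-[(TBSO)methyl]hexa-1,5-dien-1-yl}oxolan-2-one
Conditions: SmI2 (4 equiv, 0.1 M in THF), t-BuOH (4 equiv), 14 (2.5 equiv), THF, −78 to 0 °C
Reagents that add atoms: none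
Why: Samarium diiodide reduces 14 to a ketyl radical that adds to the β-carbon (C7) of butenolide 12 on the face anti to the C6 alkenyl group (ketyl–olefin radical conjugate addition), and a samarium bridge between the ketyl oxygen and the lactone carbonyl, with the small hydrogen turned over the ring, is expected to give C8 as S before t-BuOH protonates the samarium enolate.

**Step 8**
Reactants: 15 (4R,5R)-4-[(1S)-1-hydroxy-3-methylbut-3-en-1-yl]-5-{(1Z)-2-[(TBSO)methyl]hexa-1,5-dien-1-yl}oxolan-2-one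
Product: 18 (4R,5R)-4-[(1S)-1-hydroxy-3-methylbut-3-en-1-yl]-3-methylidene-5-{(1Z)-2-[(TBSO)methyl]hexa-1,5-dien-1-yl}oxolan-2-one, via Mannich base 16 (not isolated), via ammonium iodide 17 (not isolated)
Conditions: LiN(iPr)2 (2.3 equiv), THF, −78 °C; CH2=NMe2+ I− (3 equiv), −78 to 0 °C; then MeI, MeOH–CH2Cl2, rt; then aq NaHCO3, EtOAc, rt
Reagents that add atoms: N,N-dimethylmethyleneiminium iodide (Eschenmoser's salt), C=[N+](C)C.[I-]
Why: The alkoxide–enolate dianion undergoes a Mannich reaction with Eschenmoser's salt at C11 anti to the C7 substituent, and quaternisation followed by Hofmann-type elimination gives the exocyclic methylene without touching C6, C7 or C8.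

**Step 9**
Reactants: 19 methyl (2S)-3-hydroxy-2-methylpropanoate
Product: 20 methyl (2S)-3-(TBSO)-2-methylpropanoate
Conditions: TBSCl, imidazole, DMF, rt
Reagents that add atoms: tert-butyldimethylsilyl chloride (TBSCl), CC(C)(C)[Si](C)(C)Cl
Why: Standard silylation of the Roche ester hydroxyl so that the acid can be used as an acyl donor.

**Step 10**
Reactants: 20 methyl (2S)-3-(TBSO)-2-methylpropanoate
Product: 21 (2S)-3-(TBSO)-2-methylpropanoic acid
Conditions: LiOH, THF–H2O, 0 °C to rt; 1 M HCl to pH 3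
Reagents that add atoms: lithium hydroxide, [Li+].[OH-]
Why: Mild saponification of the methyl ester leaves the α-stereocentre and the silyl ether intact.

**Step 11**
Reactants: 18 (4R,5R)-4-[(1S)-1-hydroxy-3-methylbut-3-en-1-yl]-3-methylidene-5-{(1Z)-2-[(TBSO)methyl]hexa-1,5-dien-1-yl}oxolan-2-one; 21 (2S)-3-(TBSO)-2-methylpropanoic acid
Product: 22 (1S)-3-methyl-1-[(2R,3R)-4-methylidene-5-oxo-2-{(1Z)-2-[(TBSO)methyl]hexa-1,5-dien-1-yl}oxolan-3-yl]but-3-en-1-yl (2S)-3-(TBSO)-2-methylpropanoate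
Conditions: 21 (1.5 equiv), EDC·HCl (2 equiv), DMAP (0.5 equiv), CH2Cl2, 0 °C to rt
Reagents that add atoms: none
Why: Steglich esterification acylates the only free hydroxyl (C8) with retention and also blocks any lactone migration to O8.

**Step 12**
Reactants: 22 (1S)-3-methyl-1-[(2R,3R)-4-methylidene-5-oxo-2-{(1Z)-2-[(TBSO)methyl]hexa-1,5-dien-1-yl}oxolan-3-yl]but-3-en-1-yl (2S)-3-(TBSO)-2-methylpropanoate
Product: 23 (3aR,4S,6Z,10Z,11aR)-6-methyl-3-methylidene-2-oxo-10-[(TBSO)methyl]-2,3,3a,4,5,8,9,11a-octahydrocyclodeca[b]furan-4-yl (2S)-3-(TBSO)-2-methylpropanoate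
Conditions: second-generation Hoveyda–Grubbs catalyst RuCl2(H2IMes)(=CH-C6H4-2-OiPr) (15 mol %), 1,4-benzoquinone (30 mol %), toluene (1 mM), 80 °C, argon sparge
Reagents that add atoms: none
Why: Ring-closing metathesis between the terminal vinyl group (C1) and the 1,1-disubstituted alkene (C10) closes the ten-membered ring, where the cis (Z) trisubstituted alkene is the expected geometry, while closure onto the lactone methylene is disfavoured because it would put the trans C4=C5 alkene in an eight-membered ring.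

**Step 13**
Reactants: 23 (3aR,4S,6Z,10Z,11aR)-6-methyl-3-methylidene-2-oxo-10-[(TBSO)methyl]-2,3,3a,4,5,8,9,11a-octahydrocyclodeca[b]furan-4-yl (2S)-3-(TBSO)-2-methylpropanoate
Product: 24 (3aR,4S,6Z,10Z,11aR)-10-(hydroxymethyl)-6-methyl-3-methylidene-2-oxo-2,3,3a,4,5,8,9,11a-octahydrocyclodeca[b]furan-4-yl (2S)-3-hydroxy-2-methylpropanoate
Conditions: HF·pyridine, pyridine, THF, 0 °C to rt
Reagents that add atoms: none
Why: Buffered fluoride-mediated desilylation removes both primary TBS ethers without acyl migration or addition to the methylene lactone.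

**Compound list**
1 | prop-2-yn-1-ol | C#CCO | starting material
2 | but-3-en-1-ylmagnesium bromide | C=CCC[Mg]Br | starting material
3 | 4-(but-3-en-1-yl)-2,5-dihydro-1,2-oxamagnesole (magnesium chelate) | C=CCCC1=C[Mg]OC1 | intermediate (not isolated)
4 | (2Z)-2-(but-3-en-1-yl)-3-iodoprop-2-en-1-ol | I/C=C(\CO)CCC=C | intermediate
5 | tert-butyl{[(2Z)-2-(but-3-en-1-yl)-3-iodoprop-2-en-1-yl]oxy}dimethylsilane | I/C=C(\CO[Si](C)(C)C(C)(C)C)CCC=C | intermediate
6 | {(1Z)-2-[(TBSO)methyl]hexa-1,5-dien-1-yl}lithium (vinyllithium) | [Li]/C=C(\CO[Si](C)(C)C(C)(C)C)CCC=C | intermediate (not isolated)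
7 | (2Z)-3-[(TBSO)methyl]hepta-2,6-dienal | O=C/C=C(\CO[Si](C)(C)C(C)(C)C)CCC=C | intermediate
8 | methyl prop-2-ynoate | COC(=O)C#C | starting material
9 | methyl 3-(methylzincio)prop-2-ynoate (alkynylzinc) | COC(=O)C#C[Zn]C | intermediate (not isolated)
10 | methyl (4R,5Z)-6-[(TBSO)methyl]-4-hydroxydeca-5,9-dien-2-ynoate | COC(=O)C#C[C@H](O)/C=C(\CO[Si](C)(C)C(C)(C)C)CCC=C | intermediate
11 | methyl (2Z,4S,5Z)-6-[(TBSO)methyl]-4-hydroxydeca-2,5,9-trienoate (hydroxy enoate) | COC(=O)/C=C\[C@H](O)/C=C(\CO[Si](C)(C)C(C)(C)C)CCC=C | intermediate (not isolated)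
12 | (5S)-5-{(1Z)-2-[(TBSO)methyl]hexa-1,5-dien-1-yl}furan-2(5H)-one | O=C1O[C@H](/C=C(\CO[Si](C)(C)C(C)(C)C)CCC=C)C=C1 | intermediate
13 | 3-methylbut-3-en-1-ol | CC(=C)CCO | starting material
14 | 3-methylbut-3-enal | CC(=C)CC=O | intermediate
15 | (4R,5R)-4-[(1S)-1-hydroxy-3-methylbut-3-en-1-yl]-5-{(1Z)-2-[(TBSO)methyl]hexa-1,5-dien-1-yl}oxolan-2-one | O=C1C[C@H]([C@@H](O)CC(C)=C)[C@H](O1)/C=C(\CO[Si](C)(C)C(C)(C)C)CCC=C | intermediate
16 | (3R,4R,5R)-3-[(dimethylamino)methyl]-4-[(1S)-1-hydroxy-3-methylbut-3-en-1-yl]-5-{(1Z)-2-[(TBSO)methyl]hexa-1,5-dien-1-yl}oxolan-2-one (Mannich base) | CN(C)C[C@@H]1C(=O)O[C@H](/C=C(\CO[Si](C)(C)C(C)(C)C)CCC=C)[C@H]1[C@@H](O)CC(C)=C | intermediate (not isolated)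
17 | trimethylammonium iodide of 16 (N-methylated Mannich base) | C[N+](C)(C)C[C@@H]1C(=O)O[C@H](/C=C(\CO[Si](C)(C)C(C)(C)C)CCC=C)[C@H]1[C@@H](O)CC(C)=C.[I-] | intermediate (not isolated)
18 | (4R,5R)-4-[(1S)-1-hydroxy-3-methylbut-3-en-1-yl]-3-methylidene-5-{(1Z)-2-[(TBSO)methyl]hexa-1,5-dien-1-yl}oxolan-2-one | C=C1C(=O)O[C@H](/C=C(\CO[Si](C)(C)C(C)(C)C)CCC=C)[C@H]1[C@@H](O)CC(C)=C | intermediate
19 | methyl (2S)-3-hydroxy-2-methylpropanoate | COC(=O)[C@@H](C)CO | starting material
20 | methyl (2S)-3-(TBSO)-2-methylpropanoate | COC(=O)[C@@H](C)CO[Si](C)(C)C(C)(C)C | intermediate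
21 | (2S)-3-(TBSO)-2-methylpropanoic acid | OC(=O)[C@@H](C)CO[Si](C)(C)C(C)(C)C | intermediate
22 | (1S)-3-methyl-1-[(2R,3R)-4-methylidene-5-oxo-2-{(1Z)-2-[(TBSO)methyl]hexa-1,5-dien-1-yl}oxolan-3-yl]but-3-en-1-yl (2S)-3-(TBSO)-2-methylpropanoate | C=C1C(=O)O[C@H](/C=C(\CO[Si](C)(C)C(C)(C)C)CCC=C)[C@H]1[C@@H](OC(=O)[C@@H](C)CO[Si](C)(C)C(C)(C)C)CC(C)=C | intermediate
23 | (3aR,4S,6Z,10Z,11aR)-6-methyl-3-methylidene-2-oxo-10-[(TBSO)methyl]-2,3,3a,4,5,8,9,11a-octahydrocyclodeca[b]furan-4-yl (2S)-3-(TBSO)-2-methylpropanoate | C=C1C(=O)O[C@@H]2/C=C(\CO[Si](C)(C)C(C)(C)C)CC/C=C(/C)C[C@H](OC(=O)[C@@H](C)CO[Si](C)(C)C(C)(C)C)[C@@H]12 | intermediate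
24 | (3aR,4S,6Z,10Z,11aR)-10-(hydroxymethyl)-6-methyl-3-methylidene-2-oxo-2,3,3a,4,5,8,9,11a-octahydrocyclodeca[b]furan-4-yl (2S)-3-hydroxy-2-methylpropanoate | C=C1C(=O)O[C@@H]2/C=C(\CO)CC/C=C(/C)C[C@H](OC(=O)[C@@H](C)CO)[C@@H]12 | target

**Step count**
Total: 13 steps. Longest linear sequence: 10 steps (1, 2, 3, 4, 5, 7, 8, 11, 12, 13).

**Three steps most likely to fail**

Step 12 (ring closure). A ten-membered ring with a new trisubstituted alkene is a hard metathesis, and oligomers or engagement of the methylene lactone are possible. The fallback sets out from 15 and comes back at 23. It moves the ring closure ahead of the two steps that add the acrylate-type alkene and the bulky acyl group: 15 is cyclised with the same ruthenium catalyst at high dilution to the macrocyclic hydroxy lactone F1, F1 is methylenated as in step 8 through the macrocyclic Mannich base F2 and the macrocyclic ammonium iodide F3 to the macrocyclic methylene hydroxy lactone F4, and F4 is esterified with 21 (EDC·HCl, DMAP) to give 23.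

Step 7 (ketyl coupling). The C7 configuration is reliable, but the C8 configuration rests on a chelate model, and pinacol coupling of 14 competes. The fallback sets out from crude 15 and comes back at 15. The mixture of 15 and its C8 epimer F5 is oxidised with Dess–Martin periodinane to the single ketone F6, and F6 is reduced with (R)-Me-CBS oxazaborolidine and catecholborane at −78 °C, so that C8 is set by the reagent and not by the radical step.

Step 4 (asymmetric alkynylation). Enantioselectivity on a hindered (Z)-β,β-disubstituted enal is not assured. The fallback sets out from 7 and comes back at 10. The lithium acetylide F7 (from 8 and LiN(SiMe3)2, THF, −78 °C) is added to 7 to give the racemic propargylic alcohol F8, Dess–Martin oxidation gives the ynone F9, and (R)-Me-CBS oxazaborolidine with catecholborane reduces F9 to 10, with the alkenyl group acting as the large substituent.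

**Further compounds**
F1 | step 12 | (3aR,4S,6Z,10Z,11aR)-4-hydroxy-6-methyl-10-[(TBSO)methyl]-3a,4,5,8,9,11a-hexahydrocyclodeca[b]furan-2(3H)-one | C1C(=O)O[C@@H]2/C=C(\CO[Si](C)(C)C(C)(C)C)CC/C=C(/C)C[C@H](O)[C@@H]12
F2 | step 12 | (3R,3aR,4S,6Z,10Z,11aR)-3-[(dimethylamino)methyl]-4-hydroxy-6-methyl-10-[(TBSO)methyl]-3a,4,5,8,9,11a-hexahydrocyclodeca[b]furan-2(3H)-one | CN(C)C[C@@H]1C(=O)O[C@@H]2/C=C(\CO[Si](C)(C)C(C)(C)C)CC/C=C(/C)C[C@H](O)[C@@H]12
F3 | step 12 | trimethylammonium iodide of F2 | C[N+](C)(C)C[C@@H]1C(=O)O[C@@H]2/C=C(\CO[Si](C)(C)C(C)(C)C)CC/C=C(/C)C[C@H](O)[C@@H]12.[I-]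
F4 | step 12 | (3aR,4S,6Z,10Z,11aR)-4-hydroxy-6-methyl-3-methylidene-10-[(TBSO)methyl]-3a,4,5,8,9,11a-hexahydrocyclodeca[b]furan-2(3H)-one | C=C1C(=O)O[C@@H]2/C=C(\CO[Si](C)(C)C(C)(C)C)CC/C=C(/C)C[C@H](O)[C@@H]12
F5 | step 7 | (4R,5R)-4-[(1R)-1-hydroxy-3-methylbut-3-en-1-yl]-5-{(1Z)-2-[(TBSO)methyl]hexa-1,5-dien-1-yl}oxolan-2-one | O=C1C[C@H]([C@H](O)CC(C)=C)[C@H](O1)/C=C(\CO[Si](C)(C)C(C)(C)C)CCC=C
F6 | step 7 | (4S,5R)-4-(3-methylbut-3-enoyl)-5-{(1Z)-2-[(TBSO)methyl]hexa-1,5-dien-1-yl}oxolan-2-one | O=C1C[C@H](C(=O)CC(C)=C)[C@H](O1)/C=C(\CO[Si](C)(C)C(C)(C)C)CCC=C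
F7 | step 4 | lithium 3-methoxy-3-oxoprop-1-yn-1-ide | COC(=O)C#C[Li]
F8 | step 4 | methyl (5Z)-6-[(TBSO)methyl]-4-hydroxydeca-5,9-dien-2-ynoate, racemic | COC(=O)C#CC(O)/C=C(\CO[Si](C)(C)C(C)(C)C)CCC=C
F9 | step 4 | methyl (5Z)-6-[(TBSO)methyl]-4-oxodeca-5,9-dien-2-ynoate | COC(=O)C#CC(=O)/C=C(\CO[Si](C)(C)C(C)(C)C)CCC=C
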